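The ochre run's first reading, at 10.0 min, shows 35 % of ring and 53 % of starting material, so 12.0 % of the charge is already neither.

| setting | grey | ochre | Tuesday's | Sunday's | Saturday's | Thursday's | Wednesday's | Monday's |
|---|---|---|---|---|---|---|---|---|
| starting material | 0.62 M | 1.4 M | 2.0 M | 2.0 M | 2.0 M | 2.0 M | 1.0 M | 1.0 M |
| temperature | 5 °C | 49 °C | 25 °C | 10 °C | 55 °C | 40 °C | 65 °C | −15 °C |
| remark | run made earlier | run made earlier |  |  |  |  |  |  |
| time |  |  | 4.0 h | 4.0 h | 4.0 h | 4.0 h | 4.0 h | 4.0 h |

grey run (percent of the starting material charged)

| time / h | ring / % | starting material / % |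
|---|---|---|
| 0.500 | 1 | 98 |
| 2.00 | 4 | 96 |
| 2.50 | 5 | 95 |
| 4.00 | 7 | 96 |
| 6.00 | 4 | 93 |
| 8.00 | 8 | 88 |
| 10.0 | 10 | 88 |

ochre run (percent of the starting material charged)

| time / min | ring / % | starting material / % |
|---|---|---|
| 10.0 | 35 | 53 |
| 20.0 | 57 | 29 |
| 30.0 | 65 | 19 |
| 50.0 | 75 | 9 |
| 60.0 | 79 | 5 |
| 80.0 | 79 | 1 |

(scatter of a reading: 1.5 percentage points)

- a reading or a percentage of ring counts all its forms, free or not

* the flasks put in order of amount of ring, in percent of the starting material charged, best first, at 4.0 h (Tuesday's / Sunday's / Saturday's / Thursday's / Wednesday's / Monday's)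
* the same order at 15 h (Tuesday's / Sunday's / Saturday's / Thursday's / Wednesday's / Monday's)
* the amount of ring, in percent of the starting material charged of the flask you put first, at 4.0 h
* the amount of ring, in percent of the starting material charged of the flask you put last, at 4.0 h

The bench rule says: let the flask finish, and a hotter bath merely gets you to the same ring sooner. So I ask what a finished flask holds. In ochre, each part of ring comes with 0.343 parts lost up to the first reading, but with 0.182 between the first and last readings. In ochre the loss per part of ring thins as the starting material thins, so I divide it by the mean strength over the first interval. That gives the split, a selectivity factor: charge lost per part of ring, per unit of strength of starting material. It is a reading and carries the scatter of 1.5 percentage points per reading.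

split = 0.320 L mol⁻¹

Adding up that loss from the full charge to none, with the split held at its ochre reading, gives my reckoning of the finished ring:

finished ring, as a fraction of the charge = ln(1 + split × strength) / (split × strength)

at 2.0 M: 77.3 %

at 1.0 M: 86.8 %

The rule needs ring that stands still once made. Ochre's ring reads the same at 60.0 min and 80.0 min, but that is 20.0 min of standing, and 4.0 h is 12.0 times as long. Those readings come from 49 °C, and the baths of Saturday's and Wednesday's are hotter, so they say little of how ring stands in those two flasks. So I do not take the finished ring at 1.0 M as my estimate for Wednesday's.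

The forecast orders the flasks Wednesday's > Thursday's > Saturday's > Tuesday's > Sunday's > Monday's at 4.0 h and Wednesday's > Thursday's > Saturday's > Tuesday's > Sunday's > Monday's at 15 h, with 84 % for the first and 0.2 % for the last: “Wednesday finishes at the better dilution.”

Thursday's holds the most ring at 4.0 h, 70.6 %. The order is Thursday's > Saturday's > Wednesday's > Tuesday's > Sunday's > Monday's at 4.0 h and Thursday's > Tuesday's > Saturday's > Sunday's > Wednesday's > Monday's at 15 h, and Monday's holds 0.145 % at 4.0 h.

    crystals ⇌ ring, rate k1*(cs1 - [ring]) while solid is left; crystals form when [ring] > cs1 (solubility = 1.80 M, k = 0.0930 min⁻¹)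
    starting material → ring (k = 0.00260 min⁻¹, Ea = 97.0 kJ mol⁻¹)
    ring → over-reaction product (k = 9.30 × 10⁻⁶ min⁻¹, Ea = 114 kJ mol⁻¹)
    2 starting material → open dimer (k = 8.00 × 10⁻⁴ L mol⁻¹ min⁻¹, Ea = 77.0 kJ mol⁻¹)
    (constants at 25 °C)

In Thursday's, the half-life of dissolved ring by over-reaction alone, 140 h, is long against 4.0 h. The split's finished ring for Thursday's charge, 77.3 %, stands 6.7 points above the ring found.

Take a neighbour, Monday's charge kept at 10 °C, with 86.3 % of the starting material left at 4.00 h. At the mean strength of those hours the split, read at 49 °C, gives 0.298 parts lost per part of ring. At 4.00 h that neighbour holds 6.41 % of open dimer against 7.29 % of ring, which is 0.879 parts, higher than the split gave.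

All runs were computed with made-up constants.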